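Ring D of the target is an indole: C13 carries the acyl carbon, C12b carries the indol-2-yl unit (rings A and B), and benzo ring E has bromine at C3, para to C13a. This is the pattern delivered when an N-arylhydroxylamine adds through oxygen to a conjugated ynoate and the adduct undergoes [3,3] rearrangement and cyclodehydration. One operation therefore forms C13–C13a and N5–C12b and closes ring D. The partners are N-(3-bromophenyl)hydroxylamine and an unprotected indol-2-yl propiolate carrying a 2-chloroethyl arm at the future C7a. Chloride is chosen because it should tolerate the amine catalyst yet later close ring C on N5.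

Key step: step 5

Remark: atom numbers are those of 12H-pyrido[1,2-a:3,4-b']diindole. Ring A is the benzo ring of the N12–H indole, ring B its pyrrole ring, ring C the six-membered ring containing N5, ring D the pyrrole ring bearing C13, and ring E the brominated benzo ring. Intermediate 8 is drawn as the Z isomer expected from anti addition; either geometry can rearrange.

Step 1
Reactants: 1 tryptophol (2-(1H-indol-3-yl)ethanol)
Product: 2 3-(2-chloroethyl)-1H-indole
Conditions: PPh3, CCl4, MeCN, rt to 50 °C
Reagents that add atoms: carbon tetrachloride, ClC(Cl)(Cl)Cl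
Why: Appel reaction, in which the alkoxyphosphonium ion of the primary alcohol is displaced by chloride under neutral conditions that leave the indole N–H untouched.

Step 2
Reactants: 2 3-(2-chloroethyl)-1H-indole
Product: 3 3-(2-chloroethyl)-2-iodo-1H-indole
Conditions: NIS, CH2Cl2, 0 °C, dark; aq. Na2S2O3 work-up, used crude
Reagents that add atoms: N-iodosuccinimide, O=C1CCC(=O)N1I
Why: Electrophilic aromatic iodination of a 3-alkylindole, which with C3 blocked places iodine at C2 as established for indoles of the tryptamine amide type, and which is not reversed because succinimide and not HI is the by-product.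

Step 3
Reactants: 3 3-(2-chloroethyl)-2-iodo-1H-indole; 4 methyl propiolate
Product: 5 methyl 3-[3-(2-chloroethyl)-1H-indol-2-yl]prop-2-ynoate
Conditions: PdCl2(PPh3)2 (5 mol%), CuI (10 mol%), K2CO3, THF, 40–60 °C, 4 (3 equiv) added in portions
Reagents that add atoms: none
Why: Sonogashira coupling of an aryl iodide with a propiolate ester, run with K2CO3 in place of an amine base so that amine-induced Michael addition and oligomerisation of the propiolate are suppressed.

Step 4
Reactants: 6 1-bromo-3-nitrobenzene
Product: 7 N-(3-bromophenyl)hydroxylamine
Conditions: Zn dust, NH4Cl, EtOH/H2O, 0 °C to rt; filtered, extracted, used at once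
Reagents that add atoms: none
Why: Partial reduction of a nitroarene by Zn in NH4Cl-buffered medium stops at the N-arylhydroxylamine, and the aryl bromide is inert to Zn under these conditions.

Step 5
Reactants: 5 methyl 3-[3-(2-chloroethyl)-1H-indol-2-yl]prop-2-ynoate; 7 N-(3-bromophenyl)hydroxylamine
Product: 10 methyl 6-bromo-2-[3-(2-chloroethyl)-1H-indol-2-yl]-1H-indole-3-carboxylate, via O-vinyl hydroxylamine 8 (not isolated), via amino keto ester 9 (not isolated)
Conditions: DABCO (20 mol%), THF, argon, 0 °C to rt; then AcOH (cat.), 50 °C
Reagents that add atoms: none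
Why: Amine-catalysed hydroxylamine–alkyne annulation, in which 1,4-diazabicyclo[2.2.2]octane, acting as nucleophilic or general-base catalyst, delivers the hydroxylamine oxygen to the ester-polarised β-carbon of 5 (the future C12b) to give 8. The weak N–O bond of 8 then breaks in a [3,3]-sigmatropic shift, an oxygen-tethered relative of the Fischer indole rearrangement, that bonds the ester-bearing carbon C13 to an ortho carbon of the aryl ring, and tautomerisation restores the arene as 9. Ring D closes by 5-exo-trig attack of the aniline nitrogen on the C12b ketone followed by loss of water, which the trace of acetic acid assists. The closest known reaction type is the amine-catalysed synthesis of N-unprotected indole-3-carboxylates from N-arylhydroxylamines and conjugated alkynes, applied here to an internal aryl ynoate. No stereocentre is formed; the step needs O- over N-addition (the more acidic O–H is the site engaged by the base), β-regiochemistry (set by the ester) and bond formation at the ortho carbon para to bromine (the other ortho carbon is flanked by bromine), and any 4-bromo isomer should be removable by chromatography. The primary chloride, unlike a bromide or a free alcohol, should neither quaternise the catalyst at room temperature nor add to the ynoate.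

Step 6
Reactants: 10 methyl 6-bromo-2-[3-(2-chloroethyl)-1H-indol-2-yl]-1H-indole-3-carboxylate
Product: 11 methyl 3-bromo-6,7-dihydro-12H-pyrido[1,2-a:3,4-b']diindole-13-carboxylate
Conditions: K2CO3, NaI (10 mol%), DMF, 60 °C
Reagents that add atoms: none
Why: Intramolecular N-alkylation (6-exo-tet SN2 with Finkelstein assistance) by the anion of N5–H, which the C13 ester makes the more acidic N–H, whereas N12–H is less acidic and cannot reach the chloride.

Step 7
Reactants: 11 methyl 3-bromo-6,7-dihydro-12H-pyrido[1,2-a:3,4-b']diindole-13-carboxylate
Product: 12 methyl 3-bromo-12H-pyrido[1,2-a:3,4-b']diindole-13-carboxylate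
Conditions: DDQ (1.2 equiv), 1,4-dioxane, rt to 80 °C
Reagents that add atoms: none
Why: DDQ dehydrogenation, in which hydride abstraction from C7 (stabilised through C7a by N12) and loss of the C6 proton create the C6=C7 bond and the fully conjugated ring C, while the C13 ester damps further oxidation of ring D.

Step 8
Reactants: 12 methyl 3-bromo-12H-pyrido[1,2-a:3,4-b']diindole-13-carboxylate
Product: 13 (3-bromo-12H-pyrido[1,2-a:3,4-b']diindol-13-yl)methanol
Conditions: i-Bu2AlH (4 equiv), CH2Cl2/THF, −78 to 0 °C; aq. potassium sodium tartrate (KNaC4H4O6) work-up; used crude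
Reagents that add atoms: none
Why: Hydride reduction of the ester to the primary alcohol (one equivalent of hydride is spent on N12–H) leaves the aryl bromide intact, and the acid-sensitive indol-3-ylmethanol-type product is kept cold and taken on without chromatography.

Step 9
Reactants: 13 (3-bromo-12H-pyrido[1,2-a:3,4-b']diindol-13-yl)methanol
Product: 14 3-bromo-12H-pyrido[1,2-a:3,4-b']diindole-13-carbaldehyde
Conditions: activated MnO2 (15 equiv), CH2Cl2, rt
Reagents that add atoms: none
Why: MnO2 oxidation of a benzylic-type heteroarylmethanol stops at the aldehyde, which the N12–H···O=C hydrogen bond further stabilises.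

Compound list
1 | tryptophol (2-(1H-indol-3-yl)ethanol) | OCCc1c[nH]c2ccccc12 | starting material
2 | 3-(2-chloroethyl)-1H-indole | ClCCc1c[nH]c2ccccc12 | intermediate
3 | 3-(2-chloroethyl)-2-iodo-1H-indole | ClCCc1c(I)[nH]c2ccccc12 | intermediate
4 | methyl propiolate | C#CC(=O)OC | starting material
5 | methyl 3-[3-(2-chloroethyl)-1H-indol-2-yl]prop-2-ynoate | COC(=O)C#Cc1[nH]c2ccccc2c1CCCl | intermediate
6 | 1-bromo-3-nitrobenzene | O=[N+]([O-])c1cccc(Br)c1 | starting material
7 | N-(3-bromophenyl)hydroxylamine | ONc1cccc(Br)c1 | intermediate
8 | O-vinyl hydroxylamine, methyl (Z)-3-{[(3-bromophenyl)amino]oxy}-3-[3-(2-chloroethyl)-1H-indol-2-yl]prop-2-enoate | COC(=O)/C=C(\ONc1cccc(Br)c1)c1[nH]c2ccccc2c1CCCl | intermediate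
9 | amino keto ester, methyl 2-(2-amino-4-bromophenyl)-3-[3-(2-chloroethyl)-1H-indol-2-yl]-3-oxopropanoate (racemic, enolisable) | COC(=O)C(c1ccc(Br)cc1N)C(=O)c1[nH]c2ccccc2c1CCCl | intermediate
10 | methyl 6-bromo-2-[3-(2-chloroethyl)-1H-indol-2-yl]-1H-indole-3-carboxylate | COC(=O)c1c(-c2[nH]c3ccccc3c2CCCl)[nH]c2cc(Br)ccc12 | intermediate
11 | methyl 3-bromo-6,7-dihydro-12H-pyrido[1,2-a:3,4-b']diindole-13-carboxylate | COC(=O)c1c2ccc(Br)cc2n2CCc3c4ccccc4[nH]c3c12 | intermediate
12 | methyl 3-bromo-12H-pyrido[1,2-a:3,4-b']diindole-13-carboxylate | COC(=O)c1c2ccc(Br)cc2n2ccc3c4ccccc4[nH]c3c12 | intermediate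
13 | (3-bromo-12H-pyrido[1,2-a:3,4-b']diindol-13-yl)methanol | OCc1c2ccc(Br)cc2n2ccc3c4ccccc4[nH]c3c12 | intermediate
14 | 3-bromo-12H-pyrido[1,2-a:3,4-b']diindole-13-carbaldehyde | O=Cc1c2ccc(Br)cc2n2ccc3c4ccccc4[nH]c3c12 | target

Total step count: 9. Longest linear sequence: 8 steps (steps 1, 2, 3, 5, 6, 7, 8, 9); step 4 is a one-step branch.

Steps most likely to fail

Step 5. The indol-2-yl group donates into the alkyne, so conjugate addition to this internal ynoate may be slow. Attack through nitrogen, disproportionation of the hydroxylamine, or slow alkylation of the catalyst by the chloride could then take over, and bond formation at the two ortho carbons may not be fully selective. The fallback forms N5–C12b first and C13–C13a second by C–H functionalisation. Ynoate 5 would be hydroaminated with commercial 3-bromoaniline (Nc1cccc(Br)c1; Ph3PAuCl/AgOTf cat., toluene, 60 °C) to give methyl (Z)-3-[(3-bromophenyl)amino]-3-[3-(2-chloroethyl)-1H-indol-2-yl]prop-2-enoate F1. Palladium-catalysed oxidative cyclisation of this N-aryl enaminoate (Pd(OAc)2 cat., Cu(OAc)2, K2CO3, DMF, 80 °C) at the less hindered ortho C–H returns to the route at 10. If the carbonate also closes ring C in the same flask, the material enters at 11.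

Step 3. Base-induced Michael addition and oligomerisation of the propiolate, N-vinylation of the indole, or loss of iodine from the labile 2-iodoindole may outrun the coupling. The fallback delivers the alkyne as a tin reagent under base-free conditions. Compound 4 would be deprotonated with LiN(i-Pr)2 at −78 °C and quenched with Bu3SnCl to give methyl 3-(tributylstannyl)prop-2-ynoate F2. Stille coupling of F2 with 3 (Pd(PPh3)4, CuI, DMF, 40 °C) returns to the route at 5.

Step 8. The aluminium alkoxide or the free alcohol may ionise to an azafulvenium ion, leading to over-reduction at C13 or self-condensation during isolation, and the vinylogous carbamate ester may be reduced only sluggishly. The fallback gives up the C13 carbon and reinstalls it by electrophilic formylation. From 12, saponification (LiOH, aq. THF/MeOH, 60 °C) would give 3-bromo-12H-pyrido[1,2-a:3,4-b']diindole-13-carboxylic acid F3. Protodecarboxylation on warming in AcOH would give 3-bromo-12H-pyrido[1,2-a:3,4-b']diindole F4. Vilsmeier–Haack formylation (POCl3, DMF, 0 °C to rt; aq. NaOAc) at C13, the indole β-position of ring D and the most nucleophilic carbon of the ring system, rejoins the route at 14.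

Further compounds
F1 | step 5 | methyl (Z)-3-[(3-bromophenyl)amino]-3-[3-(2-chloroethyl)-1H-indol-2-yl]prop-2-enoate | COC(=O)/C=C(\Nc1cccc(Br)c1)c1[nH]c2ccccc2c1CCCl
F2 | step 3 | methyl 3-(tributylstannyl)prop-2-ynoate | CCCC[Sn](CCCC)(CCCC)C#CC(=O)OC
F3 | step 8 | 3-bromo-12H-pyrido[1,2-a:3,4-b']diindole-13-carboxylic acid | OC(=O)c1c2ccc(Br)cc2n2ccc3c4ccccc4[nH]c3c12
F4 | step 8 | 3-bromo-12H-pyrido[1,2-a:3,4-b']diindole | c1c2ccc(Br)cc2n2ccc3c4ccccc4[nH]c3c12
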